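**Assumption:** the target has no stereocentre and no stereogenic double bond (it is achiral), so "single enantiomer" is read as the single constitution shown; 1, 5 and the triazolium precatalyst are taken as commercial.

**Retrosynthetic overview**
1. 9 ⇒ 8: the 5-OH is unmasked last by chelation-controlled cleavage of the peri 5-OMe.
2. 8 ⇒ 4 + 5: ring C is the only ring built (rings A and B are bought as arenes). It is cut at C2–C3 (proposed NHC cross-acyloin) and O1–C2 (hemiketalisation/dehydration).
3. 4 ⇒ 3: the ketoaldehyde comes from the acetyl group by Riley oxidation.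
4. 3 ⇒ 1: Friedel–Crafts acetylation of 1,2,3,5-tetramethoxybenzene with in situ ortho-demethylation.

**Route**

Step 1
Reactants: 1 1,2,3,5-tetramethoxybenzene
Product: 3 2'-hydroxy-3',4',6'-trimethoxyacetophenone, via tetramethoxyacetophenone 2 (not isolated)
Conditions: AcCl (1.3 equiv), AlCl3 (2.5 equiv), Et2O, 0 °C → rt, 24 h; then ice/2 M HCl
Reagents that add atoms: acetyl chloride, CC(Cl)=O
Why: Friedel–Crafts acylation at the single (symmetry-equivalent) free ring position gives 2, whose more hindered ortho-methoxy group (flanked by C=O and OMe) is then cleaved by chelated AlCl3, the established outcome for this arene; no stereocentre is formed.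

Step 2
Reactants: 3 2'-hydroxy-3',4',6'-trimethoxyacetophenone
Product: 4 2-(2-hydroxy-3,4,6-trimethoxyphenyl)-2-oxoacetaldehyde (obtained as hydrate/cyclic hemiacetal, dehydrated by toluene azeotrope before use; drawn as the free ketoaldehyde)
Conditions: SeO2 (1.3 equiv), 1,4-dioxane/H2O (20:1), 100 °C, 6 h; filter off Se; PhMe azeotrope
Reagents that add atoms: selenium dioxide, O=[Se]=O
Why: Riley oxidation (SeO2 α-oxidation of an aryl methyl ketone through the enol and a [2,3]-shift) stops at the arylglyoxal in aqueous dioxane, and the aryl ethers and the hydrogen-bonded phenol are inert to it; no stereocentre is formed.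

Step 3
Reactants: 4 2-(2-hydroxy-3,4,6-trimethoxyphenyl)-2-oxoacetaldehyde; 5 3,4,5-trimethoxybenzaldehyde
Product: 8 3-hydroxy-5,7,8-trimethoxy-2-(3,4,5-trimethoxyphenyl)-4H-chromen-4-one, via hydroxydiketone 6 (not isolated), via cyclic hemiketal 7 (not isolated)
Conditions: 5 (1.5 equiv), 2-(pentafluorophenyl)-6,7-dihydro-5H-pyrrolo[2,1-c][1,2,4]triazol-2-ium tetrafluoroborate (15 mol%), iPr2NEt (30 mol%), 4 Å MS, THF, 40 °C, 4 added over 6 h; then TsOH·H2O (60 mol%), 65 °C, 2 h
Reagents that add atoms: none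
Why: Proposed new method: an NHC-catalysed cross-acyloin/cyclodehydration flavonol annulation, in which the triazolylidene adds to the unhindered aldehyde 5 to give its Breslow intermediate (acyl-anion equivalent), which attacks the much more electrophilic aldehyde carbon of ketoaldehyde 4 (kept at low free concentration by slow addition and by its ortho-phenol hemiacetal form) to forge C2–C3 in hydroxydiketone 6; homo-benzoin of 5 and wrong-sense adducts are reversible, whereas 6 is drained by 6-exo-trig attack of its ortho-phenol on the new aryl ketone (O1–C2, hemiketal 7) and acid-catalysed dehydration to the aromatic, hydrogen-bonded pyranone 8; the closest known reaction types are NHC-catalysed chemoselective cross-benzoin reactions of aldehydes with α-ketoester acceptors and the acid cyclodehydration that ends the Baker–Venkataraman flavone synthesis; the stereocentres of 6 and 7 form racemic and are destroyed in the dehydration.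

Step 4
Reactants: 8 3-hydroxy-5,7,8-trimethoxy-2-(3,4,5-trimethoxyphenyl)-4H-chromen-4-one
Product: 9 3,5-dihydroxy-7,8-dimethoxy-2-(3,4,5-trimethoxyphenyl)-4H-chromen-4-one (3,5-dihydroxy-7,8,3',4',5'-pentamethoxyflavone)
Conditions: BCl3 (3 equiv, 1 M in CH2Cl2), CH2Cl2, −78 → 0 °C, 2 h; then H2O/1 M HCl, rt
Reagents that add atoms: none
Why: Chelation-directed Lewis-acid ether cleavage, in which BCl3 bound to the C4 carbonyl forms a six-membered chelate with the peri 5-OMe and chloride removes only that methyl group at low temperature, the standard selective 5-O-demethylation of 5-methoxyflavones; no stereocentre is present.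

**Compound list**
1 | 1,2,3,5-tetramethoxybenzene | COc1cc(OC)c(OC)c(OC)c1 | starting material
2 | 1-(2,3,4,6-tetramethoxyphenyl)ethan-1-one (2,3,4,6-tetramethoxyacetophenone) | CC(=O)c1c(OC)cc(OC)c(OC)c1OC | intermediate (not isolated)
3 | 1-(2-hydroxy-3,4,6-trimethoxyphenyl)ethan-1-one (2'-hydroxy-3',4',6'-trimethoxyacetophenone) | CC(=O)c1c(OC)cc(OC)c(OC)c1O | intermediate
4 | 2-(2-hydroxy-3,4,6-trimethoxyphenyl)-2-oxoacetaldehyde | O=CC(=O)c1c(OC)cc(OC)c(OC)c1O | intermediate
5 | 3,4,5-trimethoxybenzaldehyde | COc1cc(C=O)cc(OC)c1OC | starting material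
6 | 2-hydroxy-1-(2-hydroxy-3,4,6-trimethoxyphenyl)-3-(3,4,5-trimethoxyphenyl)propane-1,3-dione (racemic) | COc1cc(C(=O)C(O)C(=O)c2c(OC)cc(OC)c(OC)c2O)cc(OC)c1OC | intermediate (not isolated)
7 | 2,3-dihydroxy-5,7,8-trimethoxy-2-(3,4,5-trimethoxyphenyl)-2,3-dihydro-4H-chromen-4-one (racemic, mixture of diastereomers) | COc1cc(C2(O)Oc3c(OC)c(OC)cc(OC)c3C(=O)C2O)cc(OC)c1OC | intermediate (not isolated)
8 | 3-hydroxy-5,7,8-trimethoxy-2-(3,4,5-trimethoxyphenyl)-4H-chromen-4-one | COc1cc(-c2oc3c(OC)c(OC)cc(OC)c3c(=O)c2O)cc(OC)c1OC | intermediate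
9 | 3,5-dihydroxy-7,8-dimethoxy-2-(3,4,5-trimethoxyphenyl)-4H-chromen-4-one (achiral) | COc1cc(-c2oc3c(OC)c(OC)cc(O)c3c(=O)c2O)cc(OC)c1OC | target

**Step count and risks**

Total step count: 4. Longest linear sequence: 4 steps (1 → 3 → 4 → 8 → 9); aldehyde 5 enters convergently in step 3.

The three steps most likely to fail are steps 2, 3 and 4.

Step 2 (Riley oxidation). The risks are over-oxidation to the α-keto acid and selenium attack on the very electron-rich ring position para to the phenol. The fallback sets out from 3 and comes back at 4. Compound 3 is α-nitrosated with isopentyl nitrite and NaOEt in EtOH at 0 °C to give (E)-2-(hydroxyimino)-1-(2-hydroxy-3,4,6-trimethoxyphenyl)ethan-1-one F1. Transoximation of this oximinoketone to formaldehyde (37% aq. CH2O, 2 M HCl, THF, 50 °C) releases ketoaldehyde 4, so no selenium reagent is used.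

Step 3 (the proposed new step). The risks are that the carbene adds to ketoaldehyde 4 instead of 5, that the Breslow intermediate of 4 undergoes internal redox to an α-hydroxy acyl azolium that the phenol traps as a 3-hydroxybenzofuran-2-one, that the wrong-sense acyloin forms, and that hemiketal 7 ring-contracts under base. The fallback uses only known chemistry, sets out from 3 and comes back at 8 (it also bypasses step 2).
- Compound 3 is O-acylated with 3,4,5-trimethoxybenzoyl chloride (pyridine, DMAP, 60 °C) to give 2-acetyl-3,5,6-trimethoxyphenyl 3,4,5-trimethoxybenzoate F2.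
- Baker–Venkataraman rearrangement (KOH, pyridine, 50 °C) gives 1-(2-hydroxy-3,4,6-trimethoxyphenyl)-3-(3,4,5-trimethoxyphenyl)propane-1,3-dione F3.
- Cyclodehydration (cat. H2SO4, AcOH, 100 °C) gives 5,7,8-trimethoxy-2-(3,4,5-trimethoxyphenyl)-4H-chromen-4-one F4.
- Epoxidation with dimethyldioxirane (acetone/CH2Cl2, 0 °C) gives racemic 2,3-epoxy-5,7,8-trimethoxy-2-(3,4,5-trimethoxyphenyl)chroman-4-one F5.
- This flavone oxide opens and tautomerises to 8 with cat. TsOH in CHCl3 at rt.

Step 4 (5-O-demethylation). The risks are cleavage of the hindered 8-OMe or 4'-OMe, and a 3-O/4-C=O borate chelate that slows cleavage of the 5-OMe. The fallback sets out from 8 and comes back at 9, and replaces direct cleavage by a protect–cleave–deprotect sequence. Compound 8 is acetylated (Ac2O, pyridine, rt) to give 5,7,8-trimethoxy-4-oxo-2-(3,4,5-trimethoxyphenyl)-4H-chromen-3-yl acetate F6, so that the carbonyl chelates only towards the 5-OMe. AlCl3 in MeCN at 50 °C then gives 5-hydroxy-7,8-dimethoxy-4-oxo-2-(3,4,5-trimethoxyphenyl)-4H-chromen-3-yl acetate F7. Methanolysis (K2CO3, MeOH, rt) gives 9.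

**Further compounds**
F1 | step 2 | (E)-2-(hydroxyimino)-1-(2-hydroxy-3,4,6-trimethoxyphenyl)ethan-1-one | O/N=C/C(=O)c1c(OC)cc(OC)c(OC)c1O
F2 | step 3 | 2-acetyl-3,5,6-trimethoxyphenyl 3,4,5-trimethoxybenzoate | CC(=O)c1c(OC)cc(OC)c(OC)c1OC(=O)c1cc(OC)c(OC)c(OC)c1
F3 | step 3 | 1-(2-hydroxy-3,4,6-trimethoxyphenyl)-3-(3,4,5-trimethoxyphenyl)propane-1,3-dione | COc1cc(C(=O)CC(=O)c2c(OC)cc(OC)c(OC)c2O)cc(OC)c1OC
F4 | step 3 | 5,7,8-trimethoxy-2-(3,4,5-trimethoxyphenyl)-4H-chromen-4-one | COc1cc(-c2cc(=O)c3c(OC)cc(OC)c(OC)c3o2)cc(OC)c1OC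
F5 | step 3 | 2,3-epoxy-5,7,8-trimethoxy-2-(3,4,5-trimethoxyphenyl)chroman-4-one (racemic) | COc1cc(C23Oc4c(OC)c(OC)cc(OC)c4C(=O)C2O3)cc(OC)c1OC
F6 | step 4 | 5,7,8-trimethoxy-4-oxo-2-(3,4,5-trimethoxyphenyl)-4H-chromen-3-yl acetate | COc1cc(-c2oc3c(OC)c(OC)cc(OC)c3c(=O)c2OC(C)=O)cc(OC)c1OC
F7 | step 4 | 5-hydroxy-7,8-dimethoxy-4-oxo-2-(3,4,5-trimethoxyphenyl)-4H-chromen-3-yl acetate | COc1cc(-c2oc3c(OC)c(OC)cc(O)c3c(=O)c2OC(C)=O)cc(OC)c1OC
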